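## Structural features

The target is the (E)-7-oxododec-2-enamide of a 7-aminobicyclo[3.3.1]nonan-9-one. The core is numbered C1 (bridgehead, tertiary OH), C2–C3 (cis-epoxide), C4 (CHOH), C5 (bridgehead CH), C6 (CHOH), C7 (CHN), C8 (CH2) and C9 (bridging C=O); ring A is C1–C2–C3–C4–C5–C9 and ring B is C1–C8–C7–C6–C5–C9. The seven stereocentres C1–C7 are contiguous, and the epoxide oxygen, the C4 and C6 hydroxyls and the nitrogen are all exo (on the side of the C9 bridge). Ring A therefore carries an all-cis O1/epoxide/O4 array and ring B a cis-amino alcohol with equatorial nitrogen. C9 is the carbonyl of a tertiary α-ketol (C1) and of two aldol units (C4–OH and C6–OH are both β to it), so the core is open to retro-aldol cleavage and α-ketol rearrangement with base, and the cis-epoxy alcohol is acid-sensitive. The side chain holds an enamide and a ketone that tolerate neither hydride nor hydrazine. The real difficulty is the quaternary carbinol C1: its configuration has to be tied to that of C7 across the C8 methylene while the bridged ring is closed at C5–C6 with control of C5 and C6. The key step exploits the fact that C1 carries two ring arms, C9 and C2. If C2 is raised to the ketone level and C3–C4 is unsaturated, the two arms exchange by dienol tautomerism, C1 lies on a local mirror plane of ring A, and C7 alone decides which arm closes ring B. The extra C2 carbonyl is then the handle that delivers the C4 hydroxyl and the C2=C3 double bond by an epoxy ketone transposition.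

## Logic of the disconnections

**24 to 23.** The C2–O and C3–O bonds of the epoxide are cut. The epoxide is the most acid-sensitive group and is best made last, and the allylic C4 hydroxyl (with the C1 hydroxyl on the same side) of 23 can deliver oxygen to the exo face. One ring and two stereocentres are removed. The forward step needs an oxidant that ignores the enamide and the ketones.

**23 to 16 and 22.** The amide C–N bond is cut. The side chain cannot pass through the hydrazine and dioxirane steps of the core, and the cut makes the route convergent. The forward step must acylate nitrogen in the presence of three free hydroxyls.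

**22 to 20 and 21, and 20 to 17 and 18.** The C2=C3 double bond of the acid is cut (cross-metathesis), then the bond between the ketone carbon and the pentyl group (Grignard addition to a nitrile). Both go back to commercial materials. The demands are E-selectivity and a single addition.

**16 to 15 to 13 to 12.** After removal of the carbamate and silyl groups (16 to 15), the C4 hydroxyl and the C2=C3 double bond of 15 are traced to the epoxy ketone 13 (C3–O bond re-formed, C2 carbonyl restored), and 13 to the enone 12 (C3–O and C4–O cut). The reason is that the C4 oxygen is then introduced as an epoxide on the open exo face instead of by reduction of a C4 ketone from the concave face. The demands are exo-selective epoxidation of an electron-poor alkene without base, and a transposition that spares the C9 ketone.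

**12 to 9 (key).** The C5–C6 bond (and the two O–Si bonds) is cut. The bicycle becomes a monocycle with a single stereocentre (C7), and C1, C5 and C6 are removed in one operation. The forward step must select one of two diastereotopic carbonyl arms, control the aldehyde face, and not enolise the α-amino aldehyde.

**9 to 8 to 7 to 5.** These are changes of oxidation level and protection: the lactol goes back to the primary alcohol, the amino alcohol to the N,O-acetal, and the C3=C4 double bond to the saturated dione (two C–H bonds). The demand is a desaturation that stops after one double bond.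

**5 to 4, and 4 to 1 and 2.** The C1–O bond is cut (α-hydroxylation of a β-diketone), then the C1–C8 bond (reductive alkylation of the dione with the aldehyde). The stereocentre C7 is bought with 2 and all carbons of the core are present after the first step. The demand is that the α-amino aldehyde is not epimerised.

## Other disconnections considered

**Alternative 1:** The first idea is the biomimetic one. C5–C6 is cut in a fully oxygenated ring A, and the forward key step is a base-mediated aldol of the epoxy keto aldehyde A2, made from a tyrosine-derived p-quinol A1 by hypervalent-iodine dearomatisation, epoxidation and reduction. In A1 the phenol oxygen ends at C4, but the target has C4–OH and C9=O, so a redox transposition is unavoidable. The two enone arms of A1 are diastereotopic, and any epoxidation or oxidation that tells them apart before ring closure is not under the control of C7, so C1 would form as a mixture. A direct oxa-Michael/aldol on A1 gives the C9–OH/C4=O pattern and then needs selective oxidation among three secondary alcohols. The chosen plan has the carbonyl at C9 from the start and lets C7 choose the arm.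

**Alternative 2:** A resorcinol-type amino aldehyde (oxygens at C9 and C4) is dearomatised by para-hydroxylation at C1 to the vinylogous acid A3, whose C5 adds to the aldehyde to give the bicyclic enedione A4; epoxidation and C4 reduction would finish the core. This is shorter in oxidation-state terms. However, C1 is created in the dearomatisation, when the two arms are already different and the remote C7 cannot bias the face, so both C1 epimers form and each can cyclise. The C4 ketone of A4 must also be reduced from the concave endo face in the presence of the C9 ketone, whereas hydride is expected from the exo face. The chosen plan creates C1 in a cyclisation that C7 controls and makes the C4–O bond by oxygen delivery to the exo face.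

**Alternative 3:** Ring A is closed last by ring-closing metathesis across C2=C3: the cyclohexanone A5 (ring B complete, vinyl on C1, 1-hydroxyallyl on C5) would give A6 with the second-generation Grubbs catalyst, then directed epoxidation. The metathesis itself settles none of the stereochemical problem. C1, C4, C5, C6 and C7 would have to be set one by one on a monocycle (vinyl addition to an α-diketone equivalent, acrolein aldol), the two alkenyl arms must be cis-diaxial, and the C1/C7 relation would again depend on an uncontrolled face-selective addition. The step count would be clearly higher than in the chosen plan.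

Key step: step 6

Remark: in 7, 8, 9 and 10 the carbinol carbon of the cyclohexenedione is drawn without configuration, because its two carbonyl arms exchange through the dienol; it becomes the fixed stereocentre C1 only in step 6.

## Steps

Step 1
Reactants: 1 cyclohexane-1,3-dione; 2 tert-butyl (R)-4-formyl-2,2-dimethyloxazolidine-3-carboxylate
Product: 4 tert-butyl (S)-4-[(2,6-dioxocyclohexyl)methyl]-2,2-dimethyloxazolidine-3-carboxylate, via alkylidene dione 3 (not isolated)
Conditions: Hantzsch ester (diethyl 2,6-dimethyl-1,4-dihydropyridine-3,5-dicarboxylate, 1.1 equiv), L-proline (10 mol %), CH2Cl2, rt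
Reagents that add atoms: none
Why: Amine-catalysed Knoevenagel condensation gives the strongly electrophilic alkylidene dione 3, which is reduced at once by hydride transfer from the Hantzsch ester (three-component reductive alkylation), so C-alkylation is clean and a second condensation is impossible. The stereocentre (future C7) is not a reacting centre; its descriptor changes from R to S only because the priorities change.

Step 2
Reactants: 4 tert-butyl (S)-4-[(2,6-dioxocyclohexyl)methyl]-2,2-dimethyloxazolidine-3-carboxylate
Product: 5 tert-butyl (S)-4-[(1-hydroxy-2,6-dioxocyclohexyl)methyl]-2,2-dimethyloxazolidine-3-carboxylate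
Conditions: dimethyldioxirane (1.1 equiv, acetone solution), CH2Cl2, 0 °C
Reagents that add atoms: dimethyldioxirane, CC1(C)OO1
Why: The 2-alkyl-1,3-dione is fully enolised and the neutral dioxirane epoxidises the electron-rich enol double bond; the epoxide opens to the 2-hydroxy-1,3-dione (α-hydroxylation of a β-dicarbonyl). The new carbinol carbon (future C1) still lies on a mirror plane of the ring, so no stereocentre is created.

Step 3
Reactants: 5 tert-butyl (S)-4-[(1-hydroxy-2,6-dioxocyclohexyl)methyl]-2,2-dimethyloxazolidine-3-carboxylate
Product: 7 tert-butyl (S)-4-{[2,6-dioxo-1-(trimethylsilyloxy)cyclohex-3-en-1-yl]methyl}-2,2-dimethyloxazolidine-3-carboxylate, via silyl enol ether 6 (not isolated)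
Conditions: LiN(SiMe3)2 (2.2 equiv), Me3SiCl (3 equiv), THF, −78 °C; then Pd(OAc)2 (1.1 equiv), MeCN, rt
Reagents that add atoms: chlorotrimethylsilane, C[Si](C)(C)Cl
Why: Saegusa–Ito oxidation: in-situ silylation gives the tertiary silyl ether and one silyl enol ether, and divalent palladium turns the enol ether into the enone by β-hydride elimination. A second desaturation is impossible because it would need a cumulated diene, and the nitrogen has no N–H at this stage, so the base is consumed only by the hydroxyl and the ketone.

Step 4
Reactants: 7 tert-butyl (S)-4-{[2,6-dioxo-1-(trimethylsilyloxy)cyclohex-3-en-1-yl]methyl}-2,2-dimethyloxazolidine-3-carboxylate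
Product: 8 tert-butyl N-[(2S)-1-hydroxy-3-(1-hydroxy-2,6-dioxocyclohex-3-en-1-yl)propan-2-yl]carbamate
Conditions: p-TsOH·H2O (0.1 equiv), MeOH, 0 °C to rt
Reagents that add atoms: none
Why: Acid-catalysed transacetalisation in methanol removes the N,O-isopropylidene group and the labile tertiary trimethylsilyl ether, while the tert-butyl carbamate survives catalytic sulfonic acid at room temperature.

Step 5
Reactants: 8 tert-butyl N-[(2S)-1-hydroxy-3-(1-hydroxy-2,6-dioxocyclohex-3-en-1-yl)propan-2-yl]carbamate
Product: 9 tert-butyl N-[(3S)-2-hydroxy-6,10-dioxo-1-oxaspiro[4.5]dec-8-en-3-yl]carbamate (lactol, mixture of anomers and spiro epimers)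
Conditions: Dess–Martin periodinane (1.1 equiv), CH2Cl2, 0 °C
Reagents that add atoms: none
Why: Dess–Martin oxidation of the primary alcohol of a carbamate-protected amino alcohol is fast and should not epimerise the α-centre. The aldehyde is trapped at once by the tertiary hydroxyl as a five-membered lactol, which stores it in a form that cannot enolise; one equivalent of oxidant limits over-oxidation to the lactone.

Step 6
Reactants: 9 tert-butyl N-[(3S)-2-hydroxy-6,10-dioxo-1-oxaspiro[4.5]dec-8-en-3-yl]carbamate
Product: 12 tert-butyl N-[(1S,5R,6R,7S)-2,9-dioxo-1,6-bis(triethylsilyloxy)bicyclo[3.3.1]non-3-en-7-yl]carbamate, via open hydroxy aldehyde 10 (not isolated), via bicyclic aldol 11 (not isolated)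
Conditions: MgBr2·OEt2 (1.5 equiv), i-Pr2NEt (1.2 equiv), CH2Cl2, −40 to 0 °C; then 2,6-lutidine (4 equiv), Et3SiOTf (3 equiv), −78 to −20 °C
Reagents that add atoms: triethylsilyl trifluoromethanesulfonate, CC[Si](CC)(CC)OS(=O)(=O)C(F)(F)F
Why: The lactol opens to hydroxy aldehyde 10, whose cyclohex-4-ene-1,3-dione is a vinylogous 1,3-dicarbonyl that MgBr2 and a tertiary amine convert by soft enolisation into a magnesium dienolate in which the two carbonyl arms on the carbinol carbon are equivalent; its terminus C5 adds to the magnesium-bound aldehyde C6 in an intramolecular aldol addition. The closest known reaction type is the Hajos–Parrish-type desymmetrising aldol of 2,2-disubstituted cyclohexane-1,3-diones, here run as a magnesium-mediated direct aldol. Ring B is closed in the 6-(enolendo)-exo-trig mode through a chair in which the C1–C8–C7–C6 tether is diaxial on ring A, so C5 can only be formed cis to C8. C1 becomes a stereocentre through the choice of arm: with (S)-C7 only one arm lets the carbamate nitrogen sit equatorial on the forming chair, the other would put it axial over ring A, so C7 fixes C1 and C5. C6 is controlled by the six-membered magnesium chelate between the dienolate oxygen and the aldehyde oxygen, which keeps the new C6–O bond gauche to C9 and therefore exo. The selectivities needed are arm selection, the aldehyde face and retention at C7; the first two rest on the chair and the chelate, the third on the low concentration of free aldehyde (lactol reservoir), the weak base that the acidic dienol allows, and the low temperature. Dehydration is excluded because it would need a bridgehead double bond (Bredt's rule), and silylation of the aldolate in the same flask closes the retro-aldol path and protects both hydroxyls for steps 7 and 8.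

Step 7
Reactants: 12 tert-butyl N-[(1S,5R,6R,7S)-2,9-dioxo-1,6-bis(triethylsilyloxy)bicyclo[3.3.1]non-3-en-7-yl]carbamate
Product: 13 tert-butyl N-[(1R,3S,4S,5R,6R,7S)-3,4-epoxy-2,9-dioxo-1,6-bis(triethylsilyloxy)bicyclo[3.3.1]nonan-7-yl]carbamate (exo epoxide)
Conditions: dimethyldioxirane (excess, acetone solution), CH2Cl2, 0 °C to rt
Reagents that add atoms: dimethyldioxirane, CC1(C)OO1
Why: Neutral electrophilic epoxidation of the enone by the dioxirane avoids the basic peroxide conditions that would invite retro-Claisen or retro-aldol cleavage of the non-enolisable β-diketone. The reagent should approach from the exo face because the endo face of C3=C4 is covered by C6 and C8, so the C4–O bond is set exo.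

Step 8
Reactants: 13 tert-butyl N-[(1R,3S,4S,5R,6R,7S)-3,4-epoxy-2,9-dioxo-1,6-bis(triethylsilyloxy)bicyclo[3.3.1]nonan-7-yl]carbamate
Product: 15 tert-butyl N-[(1S,4R,5R,6R,7S)-4-hydroxy-9-oxo-1,6-bis(triethylsilyloxy)bicyclo[3.3.1]non-2-en-7-yl]carbamate, via hydrazone 14 (not isolated)
Conditions: N2H4·H2O (2 equiv), AcOH (cat.), MeOH, 0 °C to rt; acetone quench
Reagents that add atoms: none
Why: Wharton transposition: the hydrazone of the epoxy ketone opens the epoxide to an alkenyl diazene that loses nitrogen, which places the double bond at C2=C3 and leaves the epoxide oxygen on C4 with retention, that is exo. Hydrazone formation at the hindered C9 ketone is reversible and unproductive, so material should funnel through the irreversible fragmentation at C2.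

Step 9
Reactants: 15 tert-butyl N-[(1S,4R,5R,6R,7S)-4-hydroxy-9-oxo-1,6-bis(triethylsilyloxy)bicyclo[3.3.1]non-2-en-7-yl]carbamate
Product: 16 (1S,4R,5R,6R,7S)-7-amino-1,4,6-trihydroxybicyclo[3.3.1]non-2-en-9-one, trifluoroacetate salt
Conditions: CF3CO2H/H2O (9:1), 0 °C; evaporation with toluene
Reagents that add atoms: trifluoroacetic acid, OC(=O)C(F)(F)F
Why: Aqueous trifluoroacetic acid cleaves the tert-butyl carbamate and both triethylsilyl ethers in one operation. The allylic alcohol and the α-ketol are flanked by the electron-withdrawing C9 carbonyl, which should disfavour ionisation at 0 °C.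

Step 10
Reactants: 17 hex-5-enenitrile; 18 pentylmagnesium bromide
Product: 20 undec-1-en-6-one, via magnesium ketiminate 19 (not isolated)
Conditions: CuBr·SMe2 (2 mol %), Et2O, reflux; then 2 M HCl, rt
Reagents that add atoms: water, O
Why: A Grignard reagent adds once to a nitrile (the copper bromide catalyst suppresses α-deprotonation), and the magnesium ketiminate is hydrolysed to the ketone only on acidic work-up, so over-addition cannot occur.

Step 11
Reactants: 20 undec-1-en-6-one; 21 acrylic acid
Product: 22 (E)-7-oxododec-2-enoic acid
Conditions: second-generation Grubbs catalyst RuCl2(=CHPh)(PCy3)(H2IMes) (3 mol %), acrylic acid (3 equiv), CH2Cl2, 40 °C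
Reagents that add atoms: none
Why: Olefin cross-metathesis of a terminal alkene with excess acrylic acid should give the thermodynamically favoured E-enoic acid; the ketone is inert to the ruthenium carbene.

Step 12
Reactants: 16 (1S,4R,5R,6R,7S)-7-amino-1,4,6-trihydroxybicyclo[3.3.1]non-2-en-9-one, trifluoroacetate salt; 22 (E)-7-oxododec-2-enoic acid
Product: 23 (E)-7-oxo-N-[(1S,4R,5R,6R,7S)-1,4,6-trihydroxy-9-oxobicyclo[3.3.1]non-2-en-7-yl]dodec-2-enamide
Conditions: EDC·HCl (1.2 equiv), HOBt, N-methylmorpholine (2.5 equiv), DMF, 0 °C to rt
Reagents that add atoms: none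
Why: Carbodiimide/HOBt amide coupling acylates the primary amine far faster than the three hydroxyls, so no hydroxyl protection is needed and no stereocentre is touched.

Step 13
Reactants: 23 (E)-7-oxo-N-[(1S,4R,5R,6R,7S)-1,4,6-trihydroxy-9-oxobicyclo[3.3.1]non-2-en-7-yl]dodec-2-enamide
Product: 24 (E)-N-[(1S,2S,3S,4S,5S,6R,7S)-2,3-epoxy-1,4,6-trihydroxy-9-oxobicyclo[3.3.1]nonan-7-yl]-7-oxododec-2-enamide (core numbering as above)
Conditions: VO(acac)2 (5 mol %), t-BuOOH (1.5 equiv, decane solution), CH2Cl2, 0 °C to rt
Reagents that add atoms: tert-butyl hydroperoxide, CC(C)(C)OO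
Why: Vanadium-catalysed hydroxyl-directed epoxidation: the hydroperoxide is delivered within a vanadate ester of the pseudo-axial C4 hydroxyl (the C1 hydroxyl lies on the same side), so oxygen should add to the exo face of C2=C3 and give the cis-epoxy alcohol. The electron-poor enamide double bond and the ketones do not react.

## Compound list

1 | cyclohexane-1,3-dione | O=C1CCCC(=O)C1 | starting material
2 | tert-butyl (R)-4-formyl-2,2-dimethyloxazolidine-3-carboxylate | CC1(C)OC[C@H](C=O)N1C(=O)OC(C)(C)C | starting material
3 | tert-butyl (S)-4-[(2,6-dioxocyclohexylidene)methyl]-2,2-dimethyloxazolidine-3-carboxylate | CC1(C)OC[C@H](C=C2C(=O)CCCC2=O)N1C(=O)OC(C)(C)C | intermediate (not isolated)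
4 | tert-butyl (S)-4-[(2,6-dioxocyclohexyl)methyl]-2,2-dimethyloxazolidine-3-carboxylate | CC1(C)OC[C@H](CC2C(=O)CCCC2=O)N1C(=O)OC(C)(C)C | intermediate
5 | tert-butyl (S)-4-[(1-hydroxy-2,6-dioxocyclohexyl)methyl]-2,2-dimethyloxazolidine-3-carboxylate | CC1(C)OC[C@H](CC2(O)C(=O)CCCC2=O)N1C(=O)OC(C)(C)C | intermediate
6 | tert-butyl (S)-2,2-dimethyl-4-{[6-oxo-1,2-bis(trimethylsilyloxy)cyclohex-2-en-1-yl]methyl}oxazolidine-3-carboxylate | CC1(C)OC[C@H](CC2(O[Si](C)(C)C)C(=O)CCC=C2O[Si](C)(C)C)N1C(=O)OC(C)(C)C | intermediate (not isolated)
7 | tert-butyl (S)-4-{[2,6-dioxo-1-(trimethylsilyloxy)cyclohex-3-en-1-yl]methyl}-2,2-dimethyloxazolidine-3-carboxylate | CC1(C)OC[C@H](CC2(O[Si](C)(C)C)C(=O)CC=CC2=O)N1C(=O)OC(C)(C)C | intermediate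
8 | tert-butyl N-[(2S)-1-hydroxy-3-(1-hydroxy-2,6-dioxocyclohex-3-en-1-yl)propan-2-yl]carbamate | CC(C)(C)OC(=O)N[C@H](CO)CC1(O)C(=O)CC=CC1=O | intermediate
9 | tert-butyl N-[(3S)-2-hydroxy-6,10-dioxo-1-oxaspiro[4.5]dec-8-en-3-yl]carbamate | CC(C)(C)OC(=O)N[C@H]1CC2(OC1O)C(=O)CC=CC2=O | intermediate
10 | tert-butyl N-[(2S)-1-(1-hydroxy-2,6-dioxocyclohex-3-en-1-yl)-3-oxopropan-2-yl]carbamate | CC(C)(C)OC(=O)N[C@H](C=O)CC1(O)C(=O)CC=CC1=O | intermediate (not isolated)
11 | tert-butyl N-[(1S,5R,6R,7S)-1,6-dihydroxy-2,9-dioxobicyclo[3.3.1]non-3-en-7-yl]carbamate | CC(C)(C)OC(=O)N[C@H]1C[C@@]2(O)C(=O)[C@H](C=CC2=O)[C@H]1O | intermediate (not isolated)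
12 | tert-butyl N-[(1S,5R,6R,7S)-2,9-dioxo-1,6-bis(triethylsilyloxy)bicyclo[3.3.1]non-3-en-7-yl]carbamate | CC(C)(C)OC(=O)N[C@H]1C[C@@]2(O[Si](CC)(CC)CC)C(=O)[C@H](C=CC2=O)[C@H]1O[Si](CC)(CC)CC | intermediate
13 | tert-butyl N-[(1R,3S,4S,5R,6R,7S)-3,4-epoxy-2,9-dioxo-1,6-bis(triethylsilyloxy)bicyclo[3.3.1]nonan-7-yl]carbamate | CC(C)(C)OC(=O)N[C@H]1C[C@@]2(O[Si](CC)(CC)CC)C(=O)[C@H]([C@@H]3O[C@@H]3C2=O)[C@H]1O[Si](CC)(CC)CC | intermediate
14 | C2 hydrazone of 13, tert-butyl N-[3,4-epoxy-2-hydrazinylidene-9-oxo-1,6-bis(triethylsilyloxy)bicyclo[3.3.1]nonan-7-yl]carbamate | CC(C)(C)OC(=O)N[C@H]1C[C@@]2(O[Si](CC)(CC)CC)C(=O)[C@H]([C@@H]3O[C@@H]3C2=NN)[C@H]1O[Si](CC)(CC)CC | intermediate (not isolated)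
15 | tert-butyl N-[(1S,4R,5R,6R,7S)-4-hydroxy-9-oxo-1,6-bis(triethylsilyloxy)bicyclo[3.3.1]non-2-en-7-yl]carbamate | CC(C)(C)OC(=O)N[C@H]1C[C@@]2(O[Si](CC)(CC)CC)C(=O)[C@H]([C@H](O)C=C2)[C@H]1O[Si](CC)(CC)CC | intermediate
16 | (1S,4R,5R,6R,7S)-7-amino-1,4,6-trihydroxybicyclo[3.3.1]non-2-en-9-one trifluoroacetate | [NH3+][C@H]1C[C@@]2(O)C(=O)[C@H]([C@H](O)C=C2)[C@H]1O.[O-]C(=O)C(F)(F)F | intermediate
17 | hex-5-enenitrile | C=CCCCC#N | starting material
18 | pentylmagnesium bromide | CCCCC[Mg]Br | starting material
19 | bromomagnesium salt of undec-1-en-6-imine | CCCCCC(CCCC=C)=N[Mg]Br | intermediate (not isolated)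
20 | undec-1-en-6-one | CCCCCC(=O)CCCC=C | intermediate
21 | acrylic acid | C=CC(=O)O | starting material
22 | (E)-7-oxododec-2-enoic acid | CCCCCC(=O)CCC/C=C/C(=O)O | intermediate
23 | (E)-7-oxo-N-[(1S,4R,5R,6R,7S)-1,4,6-trihydroxy-9-oxobicyclo[3.3.1]non-2-en-7-yl]dodec-2-enamide | CCCCCC(=O)CCC/C=C/C(=O)N[C@H]1C[C@@]2(O)C(=O)[C@H]([C@H](O)C=C2)[C@H]1O | intermediate
24 | (E)-N-[(1S,2S,3S,4S,5S,6R,7S)-2,3-epoxy-1,4,6-trihydroxy-9-oxobicyclo[3.3.1]nonan-7-yl]-7-oxododec-2-enamide | CCCCCC(=O)CCC/C=C/C(=O)N[C@H]1C[C@@]2(O)C(=O)[C@H]([C@H](O)[C@@H]3O[C@@H]32)[C@H]1O | target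

## Step count and least certain steps

Total step count: 13. Longest linear sequence: 11 (steps 1 to 9, 12 and 13); steps 10 and 11 form the side-chain branch.

**Step 6 (key step).** The most likely failure is loss of configuration at C7 by enolisation of the open α-amino aldehyde. Because the ring is prochiral, this would show up as erosion of enantiomeric purity, not as a diastereomer. A second risk is incomplete control of the aldehyde face if the addition runs through an open instead of the chelated transition state. Both are made worse by the reversibility of an aldol whose leaving group is a stabilised dienolate, since each retro-aldol exposes the aldehyde to base again. The fallback moves the ring closure to the saturated dione, where the aldol is effectively irreversible, and postpones the desaturation. It sets out from 5 and returns at 12. Acid-catalysed removal of the N,O-acetal (p-TsOH·H2O, MeOH) gives the saturated amino alcohol F1, and Dess–Martin oxidation gives the saturated spiro-lactol F2. The magnesium-mediated aldol with silylation in the same flask (reagents of step 6) gives the saturated bis-silyl bicyclic dione F3, in which the C2 ketone can enolise only towards C3 because C9 is flanked by two bridgeheads. Saegusa–Ito oxidation (LiN(SiMe3)2, Me3SiCl; then Pd(OAc)2) then gives 12.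

**Step 1.** Partial racemisation can occur through iminium/enamine formation of the α-amino aldehyde with the amine catalyst, or by γ-deprotonation of the alkylidene dione before hydride transfer. The fallback replaces the condensation by an alkylation; it sets out from 2 and returns at 4. Reduction with NaBH4 gives the oxazolidine alcohol F4, and iodination (I2, PPh3, imidazole) gives the iodide F5. Commercial 1,5-dimethoxycyclohexa-1,4-diene is deprotonated at the carbon between the two enol ethers (t-BuLi, THF/HMPA, −78 °C) and alkylated with F5 to the alkylated bis-enol ether F6. Dilute aqueous oxalic acid in THF hydrolyses both enol ethers to 4.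

**Step 3.** Incomplete desaturation is possible through protodesilylation of the enol ether or protonation of the palladium enolate at the hindered, α-silyloxy-substituted dione, and palladium may be consumed unproductively. The fallback uses a selenoxide elimination; it sets out from 5 and returns at 8. Enolisation with LiN(SiMe3)2 and trapping with PhSeCl gives the α-phenylselanyl dione F7. Oxidation with H2O2/pyridine and syn-elimination of the selenoxide gives the free-hydroxyl enedione F8, which under the conditions of step 4 gives 8.

**Step 8.** Unproductive hydrazone formation at the C9 ketone may hold back material, the fragmentation at the hindered C2 hydrazone may be slow, and diimide formed from hydrazine may reduce the new double bond. The fallback is a radical version of the same transposition; it sets out from 13 and returns at 15. NaBH4/CeCl3·7H2O at −78 °C reduces the activated epoxy ketone carbonyl to the epoxy alcohol F9. 1,1′-Thiocarbonyldiimidazole with DMAP gives the imidazolyl thiocarbonate F10. Bu3SnH/AIBN in benzene at 80 °C generates the C2 radical, which opens the epoxide to the C4 alkoxy radical and gives 15 after hydrogen transfer.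

**Step 9.** Under aqueous acid the allylic C4 alcohol may ionise (allylic transposition or epimerisation), the α-ketol may rearrange, and the tertiary silyl ether may be cleaved incompletely. The fallback separates desilylation from carbamate cleavage and removes the carbamate without protic acid after the epoxide is in place; it sets out from 15 and ends at 24. HF·pyridine in THF/pyridine gives the carbamate-protected triol F11. VO(acac)2/t-BuOOH gives the carbamate-protected epoxy triol F12. Me3SiOTf/2,6-lutidine followed by methanol gives the amino epoxy triol F13, and coupling with 22 under the conditions of step 12 gives 24.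

## Further compounds

F1 | step 6 | tert-butyl N-[(2S)-1-hydroxy-3-(1-hydroxy-2,6-dioxocyclohexyl)propan-2-yl]carbamate | CC(C)(C)OC(=O)N[C@H](CO)CC1(O)C(=O)CCCC1=O
F2 | step 6 | tert-butyl N-[(3S)-2-hydroxy-6,10-dioxo-1-oxaspiro[4.5]decan-3-yl]carbamate | CC(C)(C)OC(=O)N[C@H]1CC2(OC1O)C(=O)CCCC2=O
F3 | step 6 | tert-butyl N-[(1S,5R,6R,7S)-2,9-dioxo-1,6-bis(triethylsilyloxy)bicyclo[3.3.1]nonan-7-yl]carbamate | CC(C)(C)OC(=O)N[C@H]1C[C@@]2(O[Si](CC)(CC)CC)C(=O)[C@H](CCC2=O)[C@H]1O[Si](CC)(CC)CC
F4 | step 1 | tert-butyl (S)-4-(hydroxymethyl)-2,2-dimethyloxazolidine-3-carboxylate | CC1(C)OC[C@H](CO)N1C(=O)OC(C)(C)C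
F5 | step 1 | tert-butyl (R)-4-(iodomethyl)-2,2-dimethyloxazolidine-3-carboxylate | CC1(C)OC[C@H](CI)N1C(=O)OC(C)(C)C
F6 | step 1 | tert-butyl (S)-4-[(2,6-dimethoxycyclohexa-2,5-dien-1-yl)methyl]-2,2-dimethyloxazolidine-3-carboxylate | COC1=CCC=C(OC)C1C[C@H]2COC(C)(C)N2C(=O)OC(C)(C)C
F7 | step 3 | tert-butyl (4S)-4-{[1-hydroxy-2,6-dioxo-3-(phenylselanyl)cyclohexyl]methyl}-2,2-dimethyloxazolidine-3-carboxylate | CC1(C)OC[C@H](CC2(O)C(=O)CCC([Se]c3ccccc3)C2=O)N1C(=O)OC(C)(C)C
F8 | step 3 | tert-butyl (4S)-4-[(1-hydroxy-2,6-dioxocyclohex-3-en-1-yl)methyl]-2,2-dimethyloxazolidine-3-carboxylate | CC1(C)OC[C@H](CC2(O)C(=O)CC=CC2=O)N1C(=O)OC(C)(C)C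
F9 | step 8 | tert-butyl N-[(3R,4S,5R,6R,7S)-3,4-epoxy-2-hydroxy-9-oxo-1,6-bis(triethylsilyloxy)bicyclo[3.3.1]nonan-7-yl]carbamate (C2 epimers) | CC(C)(C)OC(=O)N[C@H]1C[C@@]2(O[Si](CC)(CC)CC)C(=O)[C@H]([C@@H]3O[C@@H]3C2O)[C@H]1O[Si](CC)(CC)CC
F10 | step 8 | O-[7-(tert-butoxycarbonylamino)-3,4-epoxy-9-oxo-1,6-bis(triethylsilyloxy)bicyclo[3.3.1]nonan-2-yl] 1H-imidazole-1-carbothioate | CC(C)(C)OC(=O)N[C@H]1C[C@@]2(O[Si](CC)(CC)CC)C(=O)[C@H]([C@@H]3O[C@@H]3C2OC(=S)n4ccnc4)[C@H]1O[Si](CC)(CC)CC
F11 | step 9 | tert-butyl N-[(1S,4R,5R,6R,7S)-1,4,6-trihydroxy-9-oxobicyclo[3.3.1]non-2-en-7-yl]carbamate | CC(C)(C)OC(=O)N[C@H]1C[C@@]2(O)C(=O)[C@H]([C@H](O)C=C2)[C@H]1O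
F12 | step 9 | tert-butyl N-[2,3-exo-epoxy-1,4,6-trihydroxy-9-oxobicyclo[3.3.1]nonan-7-yl]carbamate (configuration of 24) | CC(C)(C)OC(=O)N[C@H]1C[C@@]2(O)C(=O)[C@H]([C@H](O)[C@@H]3O[C@@H]32)[C@H]1O
F13 | step 9 | 7-amino-2,3-exo-epoxy-1,4,6-trihydroxybicyclo[3.3.1]nonan-9-one (configuration of 24) | N[C@H]1C[C@@]2(O)C(=O)[C@H]([C@H](O)[C@@H]3O[C@@H]32)[C@H]1O
A1 | alternative 1 | tert-butyl N-[(2S)-1-(1-hydroxy-4-oxocyclohexa-2,5-dien-1-yl)-3-oxopropan-2-yl]carbamate | CC(C)(C)OC(=O)N[C@@H](CC1(O)C=CC(=O)C=C1)C=O
A2 | alternative 1 | tert-butyl N-[(2S)-1-(all-cis-2,3-epoxy-1,4-dihydroxy-6-oxocyclohexyl)-3-oxopropan-2-yl]carbamate | CC(C)(C)OC(=O)N[C@H](C=O)C[C@@]1(O)C(=O)C[C@H](O)[C@@H]2O[C@@H]21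
A3 | alternative 2 | tert-butyl N-[(2S)-1-(1,2-dihydroxy-4-oxocyclohexa-2,5-dien-1-yl)-3-oxopropan-2-yl]carbamate (C1 epimers) | CC(C)(C)OC(=O)N[C@H](C=O)CC1(O)C=CC(=O)C=C1O
A4 | alternative 2 | tert-butyl N-[(1S,5S,6R,7S)-1,6-dihydroxy-4,9-dioxobicyclo[3.3.1]non-2-en-7-yl]carbamate | CC(C)(C)OC(=O)N[C@H]1C[C@@]2(O)C(=O)[C@H](C(=O)C=C2)[C@H]1O
A5 | alternative 3 | benzyl N-[3-ethenyl-3,6-dihydroxy-5-(1-hydroxyprop-2-enyl)-4-oxocyclohexyl]carbamate (configuration of 24) | O=C(OCc1ccccc1)N[C@H]1C[C@@](C=C)(O)C(=O)[C@H]([C@H](O)C=C)[C@H]1O
A6 | alternative 3 | benzyl N-[(1S,4R,5R,6R,7S)-1,4,6-trihydroxy-9-oxobicyclo[3.3.1]non-2-en-7-yl]carbamate | O=C(OCc1ccccc1)N[C@H]1C[C@@]2(O)C(=O)[C@H]([C@H](O)C=C2)[C@H]1O
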